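**One-step world.** In a one-step world each substrate falls by its own first-order law, and the logarithm of the left-handed fraction left, over that of the right-handed fraction left, is a constant: the selectivity factor.

| flask | left-handed substrate | right-handed substrate | partner | protic impurity | free catalyst | remark | time |
|---|---|---|---|---|---|---|---|
| midnight | 0.50 M | 0.50 M | 1.5 M | 10 mM | 0.12 mM | run made earlier |  |
| spring | 0.50 M | 0.50 M | 1.5 M | 10 mM | 0.50 mM | run made earlier |  |
| flask | 0.50 M | 0.50 M | 1.50 M | 10.0 mM | 0.25 mM |  | 1.0 h |

| run | time / min | right-handed substrate / % | left-handed substrate / % |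
|---|---|---|---|
| midnight | 4.00 | 48 | 43 |
| midnight | 6.00 | 47 | 42 |
| midnight | 8.00 | 45 | 34 |
| midnight | 15.0 | 46 | 32 |
| midnight | 20.0 | 45 | 24 |
| midnight | 30.0 | 42 | 13 |
| midnight | 50.0 | 30 | 5 |
| spring | 2.50 | 47 | 34 |
| spring | 8.00 | 41 | 17 |
| spring | 15.0 | 34 | 5 |
| spring | 20.0 | 32 | 5 |
| spring | 30.0 | 26 | 0 |
| spring | 40.0 | 18 | 0 |
| spring | 50.0 | 19 | 3 |

(readings scatter by 2 percentage points)

- whether the excess of right-handed substrate over left-handed substrate among what is left of the two reaches 95 % by 1.0 h (no / yes)
- the highest excess of right-handed substrate over left-handed substrate among what is left of the two up to 1.0 h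

- free catalyst is single-handed; left-handed substrate and right-handed substrate are mirror images of each other, charged as a racemate, each of them at the stated concentration
- candidate steps: 2 free catalyst <-> resting dimer; free catalyst + right-handed substrate <-> catalyst intermediate B; partner + catalyst intermediate A -> free catalyst + left-handed product; 2 free catalyst -> spent catalyst; partner + protic impurity -> quenched reagent; free catalyst + left-handed substrate <-> catalyst intermediate A; partner + catalyst intermediate B -> free catalyst + right-handed product

**Reading it.** From the readings I get 6.97 in the midnight run at 20.0 min and 5.44 in the spring run at 8.00 min. I carry their mean, 6.20, as the selectivity factor.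

**Stopping point.** The wanted excess of 95 % means left-handed over right-handed substrate at 0.0256. With my selectivity factor, the right-handed substrate then stands near 24.7 % of both charged.

**Time.** The nearest spring reading is 26 % at 30.0 min. If rate followed catalyst charge, this flask would need 60.0 min, with no margin against 60 min. So I go round again. The left-handed substrate read 5 % after 50.0 min in the midnight run and 5 % after 15.0 min in the spring run, the same level, so 4.17 times the charge bought about 3.33 times the speed, a reading that carries the scatter of 2 percentage points. That is an apparent order of 0.844, which is less than first order. Put back, it gives 53.8 min.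

**The decision.** I keep 0.25 mM of catalyst and sample from 53.8 min, sooner than the full 60 min.

**The forecast.** It answers yes, with a top of 99.3 %: “Comparing ln(fraction left) for the two gives a selectivity of about 6 in both runs.” It expects the crossing at 30 to 40 min; mine stands at 53.8 min.

**The flask.** It answers yes, with a top of 98.3 %, crossing at 47.2 min with 26.2 % right-handed substrate left.

    2 free catalyst ⇌ resting dimer, settled at all times (K = 4900 M⁻¹)
    free catalyst + right-handed substrate ⇌ catalyst intermediate B (K = 3.40 M⁻¹, k = 29.0 M⁻¹ s⁻¹)
    partner + catalyst intermediate A → free catalyst + left-handed product (k = 2.50 M⁻¹ s⁻¹)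
    2 free catalyst → spent catalyst (k = 0.270 M⁻¹ s⁻¹)
    partner + protic impurity → quenched reagent (k = 0.00380 M⁻¹ s⁻¹)
    free catalyst + left-handed substrate ⇌ catalyst intermediate A (K = 11.0 M⁻¹, k = 180 M⁻¹ s⁻¹)
    partner + catalyst intermediate B → free catalyst + right-handed product (k = 1.20 M⁻¹ s⁻¹)

**After crossing.** From 33.8 % right-handed substrate at 0.500 h, my selectivity factor gives 4.41 % left-handed against the flask's 3.72 %; from the spring reading of 34 % at 15.0 min it gives 4.58 % against a reading of 5 %. At 1.00 h the flask's partner goes through catalyst intermediate A at 0.059 of its rate through catalyst intermediate B. Between the crossing and that time the right-handed substrate falls from 26.2 % to 21.7 %, while the excess ends at 98.3 %.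

All runs come from a simulation on assumed constants.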